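## Retrosynthetic overview

1. The target comes from its 3-ketone by equatorial hydride delivery (axial C3–OH), and the ketone from a 3,19-diol acid by selective C19 acetylation and oxidation.
2. The Δ7 alkene comes from an 8(17)-methylidene by radical (HAT) isomerisation; the acid comes from an ethyl ester.
3. Key disconnection C12–C13: a C12 aldehyde is used as an alkyl-carbanion equivalent (N–H hydrazone on Ru, traceless loss of N2) and adds to the β-carbon of ethyl crotonate, joining two normally electrophilic carbons and creating C13 under catalyst control.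
4. The C12 aldehyde comes from andrographolide by chemoselective oxidative excision of the butenolide.
5. No ring is formed: the trans-decalin with C4, C5, C9 and C10 is taken intact from andrographolide; C3 is inverted late.

Labdane numbering is used: C1–C10 decalin, C11–C16 side chain, C17 on C8, C18/C19 on C4, C20 on C10.

Assumption: the SMILES is read as (3S,4R,5S,9R,10S,13R)-19-acetoxy-3-hydroxylabd-7-en-15-oic acid (ent-labdane, C3–OH axial and trans to C20), i.e. the andrographolide decalin with inverted C3; andrographolide, a cheap bulk natural product, is taken as an acceptable commercial starting material.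

Assumption: the hand of the Ru/Me-BPE catalyst in step 2 is the one that gives 13R; the sense of induction is unproven and must be checked on the first run (both ligand antipodes are equally available).

## Route

Step 1
Reactants: 1 andrographolide
Product: 2 (3R,4R,5S,9R,10S)-3,19-dihydroxy-13,14,15,16-tetranorlabd-8(17)-en-12-al
Conditions: KMnO4 (1.4 equiv), THF/H2O, −10 °C, 20 min; aq NaHSO3
Reagents that add atoms: potassium permanganate, [K+].[O-][Mn](=O)(=O)=O
Why: Permanganate [3+2] addition and oxidative cleavage should be fastest at the conjugated, sterically open C12=C13 bond, while the hindered 8(17)-methylidene and the alcohols react more slowly at −10 °C, so the C12 aldehyde is released with C3, C4, C5, C9 and C10 untouched.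

Step 2
Reactants: 2 (3R,4R,5S,9R,10S)-3,19-dihydroxy-13,14,15,16-tetranorlabd-8(17)-en-12-al; 3 ethyl (E)-but-2-enoate
Product: 5 ethyl (3R,4R,5S,9R,10S,13R)-3,19-dihydroxylabd-8(17)-en-15-oate, via C12 N–H hydrazone 4 (not isolated)
Conditions: N2H4·H2O (1.2 equiv), THF, rt, 1 h; then 3 (3 equiv), [Ru(p-cymene)Cl2]2 (2.5 mol%), Me-BPE (5.5 mol%, enantiomer chosen for 13R), K3PO4 (0.5 equiv), THF, 50 °C, 24 h
Reagents that add atoms: hydrazine monohydrate, NN.O (its two N atoms are present only in 4 and leave as N2; all non-hydrogen atoms of 5 come from 2 and 3)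
Why: Proposed new method: the hydrazone binds Ru(II) as a hydrazonido ligand, its azomethine carbon (C12, formerly the electrophilic aldehyde carbon) adds through a cyclic inner-sphere transition state to the β-carbon of Ru-bound crotonate, and the resulting Ru-diazenide loses N2 with protonation of C12 (Wolff–Kishner-type release), the C2-symmetric bisphospholane differentiating the crotonate faces so that C13 is set R by the catalyst alone (the ring stereocentres are too remote to interfere); the closest known reaction is the racemic Ru/dmpe-catalysed umpolung conjugate addition of aldehyde N–H hydrazones to α,β-unsaturated esters, extended here to an aliphatic hydrazone and to a chiral dmpe analogue.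

Step 3
Reactants: 5 ethyl (3R,4R,5S,9R,10S,13R)-3,19-dihydroxylabd-8(17)-en-15-oate
Product: 7 (3R,4R,5S,9R,10S,13R)-3,19-dihydroxylabd-7-en-15-oic acid, via Δ7 ethyl ester 6 (not isolated)
Conditions: Co(salen-tBu,tBu)Cl (3 mol%), PhSiH3 (6 mol%), benzene, rt; then LiOH·H2O (5 equiv), THF/MeOH/H2O, 40 °C; 1 M HCl to pH 3
Reagents that add atoms: lithium hydroxide monohydrate, [Li+].[OH-].O (supplies the hydroxyl O of the new CO2H)
Why: Cobalt-hydride hydrogen-atom transfer to the 1,1-disubstituted alkene gives the tertiary C8 radical, and abstraction of the accessible C7–H rather than the hindered C9 methine next to quaternary C10 gives the trisubstituted Δ7 alkene under kinetic control (radical positional alkene isomerisation, no stereocentre touched), after which hydroxide saponifies the unhindered ethyl ester in the same flask.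

Step 4
Reactants: 7 (3R,4R,5S,9R,10S,13R)-3,19-dihydroxylabd-7-en-15-oic acid
Product: 8 (3R,4R,5S,9R,10S,13R)-19-acetoxy-3-hydroxylabd-7-en-15-oic acid
Conditions: Ac2O (1.3 equiv), pyridine, CH2Cl2, 0 °C; aq NaHCO3, then pH 3
Reagents that add atoms: acetic anhydride, CC(=O)OC(C)=O
Why: Kinetically controlled selective esterification acylates the primary C19 hydroxyl in preference to the hindered secondary C3 hydroxyl next to quaternary C4, and any mixed anhydride formed at the acid is hydrolysed on bicarbonate work-up.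

Step 5
Reactants: 8 (3R,4R,5S,9R,10S,13R)-19-acetoxy-3-hydroxylabd-7-en-15-oic acid
Product: 9 (4R,5S,9R,10S,13R)-19-acetoxy-3-oxolabd-7-en-15-oic acid
Conditions: Dess–Martin periodinane (1.3 equiv), CH2Cl2, rt
Reagents that add atoms: none
Why: Dess–Martin oxidation converts the only remaining alcohol into the 3-ketone under neutral conditions, and because C4 is quaternary neither acetate β-elimination nor epimerisation is possible while alkene, acetate and acid are inert.

Step 6
Reactants: 9 (4R,5S,9R,10S,13R)-19-acetoxy-3-oxolabd-7-en-15-oic acid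
Product: 10 (3S,4R,5S,9R,10S,13R)-19-acetoxy-3-hydroxylabd-7-en-15-oic acid
Conditions: L-Selectride (2.5 equiv), THF, −78 °C, 1 h; 1 M HCl to pH 3–4 at −78 → 0 °C
Reagents that add atoms: none
Why: In this diastereoselective ketone reduction the bulky tri-sec-butylborohydride approaches the 4,4-disubstituted cyclohexanone from the equatorial direction (axial approach is blocked by the axial hydrogens at C1 and C5), giving the axial 3S alcohol trans to C20 as in 3-oxo-triterpenoid to 3-epi-alcohol reductions, while the carboxylate and the neopentyl acetate are not reduced at −78 °C and the trans-diaxial O3/C19 arrangement prevents acyl migration.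

## Compound list

1 | andrographolide, (3E,4S)-3-{2-[(1R,4aS,5R,6R,8aS)-6-hydroxy-5-(hydroxymethyl)-5,8a-dimethyl-2-methylidenedecahydronaphthalen-1-yl]ethylidene}-4-hydroxyoxolan-2-one | OC[C@@]1(C)[C@H]2CCC(=C)[C@@H](C/C=C3/C(=O)OC[C@H]3O)[C@]2(C)CC[C@H]1O | starting material
2 | (3R,4R,5S,9R,10S)-3,19-dihydroxy-13,14,15,16-tetranorlabd-8(17)-en-12-al | OC[C@@]1(C)[C@H]2CCC(=C)[C@@H](CC=O)[C@]2(C)CC[C@H]1O | intermediate
3 | ethyl (E)-but-2-enoate (ethyl crotonate) | C/C=C/C(=O)OCC | starting material
4 | (E)-hydrazone (C12=N–NH2) of aldehyde 2 | OC[C@@]1(C)[C@H]2CCC(=C)[C@@H](C/C=N/N)[C@]2(C)CC[C@H]1O | intermediate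
5 | ethyl (3R,4R,5S,9R,10S,13R)-3,19-dihydroxylabd-8(17)-en-15-oate | OC[C@@]1(C)[C@H]2CCC(=C)[C@@H](CC[C@@H](C)CC(=O)OCC)[C@]2(C)CC[C@H]1O | intermediate
6 | ethyl (3R,4R,5S,9R,10S,13R)-3,19-dihydroxylabd-7-en-15-oate | OC[C@@]1(C)[C@H]2CC=C(C)[C@@H](CC[C@@H](C)CC(=O)OCC)[C@]2(C)CC[C@H]1O | intermediate
7 | (3R,4R,5S,9R,10S,13R)-3,19-dihydroxylabd-7-en-15-oic acid | OC[C@@]1(C)[C@H]2CC=C(C)[C@@H](CC[C@@H](C)CC(=O)O)[C@]2(C)CC[C@H]1O | intermediate
8 | (3R,4R,5S,9R,10S,13R)-19-acetoxy-3-hydroxylabd-7-en-15-oic acid (3-OH equatorial) | CC(=O)OC[C@@]1(C)[C@H]2CC=C(C)[C@@H](CC[C@@H](C)CC(=O)O)[C@]2(C)CC[C@H]1O | intermediate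
9 | (4R,5S,9R,10S,13R)-19-acetoxy-3-oxolabd-7-en-15-oic acid | CC(=O)OC[C@@]1(C)[C@H]2CC=C(C)[C@@H](CC[C@@H](C)CC(=O)O)[C@]2(C)CCC1=O | intermediate
10 | (3S,4R,5S,9R,10S,13R)-19-acetoxy-3-hydroxylabd-7-en-15-oic acid (3-OH axial) | CC(=O)OC[C@@]1(C)[C@H]2CC=C(C)[C@@H](CC[C@@H](C)CC(=O)O)[C@]2(C)CC[C@@H]1O | target

## Step count and risks

Total step count: 6. Longest linear sequence: 6 steps (1 → 10).

The three steps most likely to fail are step 2 (highest risk), step 1 and step 3.

Step 1 (competition from the 8(17)-alkene, over-oxidation of the aldehyde). The fallback sets out from 1 and comes back at 2. Weitz–Scheffer epoxidation (t-BuOOH, DBU, CH2Cl2, 0 °C), which can only attack the electron-poor C12=C13 bond, gives 12,13-epoxy-12,13-dihydroandrographolide F1 as an inconsequential mixture of epoxide diastereomers. Periodic acid (H5IO6, THF/H2O, 0 °C) then opens and cleaves the epoxide to give 2.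

Step 2 (aliphatic hydrazone, β-substituted acceptor, unproven enantio-induction). The fallback sets out from 2 and comes back at 7, replacing the carbanion-equivalent at C12 by a homoenolate at C13. NaBH4 (MeOH, 0 °C) reduces 2 to (3R,4R,5S,9R,10S)-13,14,15,16-tetranorlabd-8(17)-ene-3,12,19-triol F2. I2/PPh3/imidazole (CH2Cl2, 0 °C) converts only the unhindered primary C12 hydroxyl (C19 is neopentyl, C3 secondary) into 12-iodo-13,14,15,16-tetranorlabd-8(17)-ene-3,19-diol F3. A nickel-hydride-catalysed, β-selective enantioselective hydroalkylation of (E)-1-(morpholin-4-yl)but-2-en-1-one (NiI2, chiral bis(oxazoline), (EtO)2MeSiH, KF, DMA, rt), in which the chelated β-nickelated amide couples with the iodide, gives the (13R)-labd-8(17)-en-15-oic acid morpholine amide F4. This is isomerised under the step 3 cobalt conditions to the (13R)-labd-7-en-15-oic acid morpholine amide F5 and hydrolysed (KOH, ethylene glycol/H2O, 130 °C) to 7.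

Step 3 (Δ7 versus Δ8(9) regioselectivity). The fallback sets out from 5 and comes back at 6, which is saponified as in step 3. Ozonolysis (O3, CH2Cl2/MeOH, −78 °C; Me2S) gives ethyl 3,19-dihydroxy-8-oxo-17-norlabdan-15-oate F6. KHMDS (3.1 equiv, the two hydroxyls being deprotonated first; THF, −78 °C) enolises kinetically towards the C7 methylene, and N-(5-chloropyridin-2-yl)triflimide traps the enolate as ethyl 3,19-dihydroxy-8-(trifluoromethanesulfonyloxy)-17-norlabd-7-en-15-oate F7. Fe(acac)3-catalysed coupling with MeMgBr (THF/NMP, −20 °C) installs C17 regiospecifically and gives 6.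

## Further compounds

F1 | step 1 | 12,13-epoxy-12,13-dihydroandrographolide (epoxide diastereomers) | OC[C@@]1(C)[C@H]2CCC(=C)[C@@H](CC3OC34C(=O)OC[C@H]4O)[C@]2(C)CC[C@H]1O
F2 | step 2 | (3R,4R,5S,9R,10S)-13,14,15,16-tetranorlabd-8(17)-ene-3,12,19-triol | OC[C@@]1(C)[C@H]2CCC(=C)[C@@H](CCO)[C@]2(C)CC[C@H]1O
F3 | step 2 | 12-iodo-13,14,15,16-tetranorlabd-8(17)-ene-3,19-diol | OC[C@@]1(C)[C@H]2CCC(=C)[C@@H](CCI)[C@]2(C)CC[C@H]1O
F4 | step 2 | (13R)-3,19-dihydroxylabd-8(17)-en-15-oic acid morpholine amide | OC[C@@]1(C)[C@H]2CCC(=C)[C@@H](CC[C@@H](C)CC(=O)N3CCOCC3)[C@]2(C)CC[C@H]1O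
F5 | step 2 | (13R)-3,19-dihydroxylabd-7-en-15-oic acid morpholine amide | OC[C@@]1(C)[C@H]2CC=C(C)[C@@H](CC[C@@H](C)CC(=O)N3CCOCC3)[C@]2(C)CC[C@H]1O
F6 | step 3 | ethyl (13R)-3,19-dihydroxy-8-oxo-17-norlabdan-15-oate | OC[C@@]1(C)[C@H]2CCC(=O)[C@@H](CC[C@@H](C)CC(=O)OCC)[C@]2(C)CC[C@H]1O
F7 | step 3 | ethyl (13R)-3,19-dihydroxy-8-(trifluoromethanesulfonyloxy)-17-norlabd-7-en-15-oate | OC[C@@]1(C)[C@H]2CC=C(OS(=O)(=O)C(F)(F)F)[C@@H](CC[C@@H](C)CC(=O)OCC)[C@]2(C)CC[C@H]1O
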